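## Numbering used throughout

1 2,3-dimethoxyphenol · 2 2,3-dimethoxy-1,4-benzoquinone · 3 2,3-dimethoxyhydroquinone · 4 1,4-bis(benzyloxy)-2,3-dimethoxybenzene · 5 aryl iminium salt (in flask) · 6 2,5-bis(benzyloxy)-3,4-dimethoxybenzaldehyde · 7 paeonol · 8 aldol adduct (in flask) · 9 2'-hydroxychalcone · 10 flavanone (in flask) · 11 2',5'-bis(benzyloxy)-7,3',4'-trimethoxyflavone · 12 2',5'-dihydroxy-7,3',4'-trimethoxyflavone · 13 2',5'-diacetoxy-7,3',4'-trimethoxyflavone · 14 C5 trifluoroacetate of 15 (in flask) · 15 2',5'-diacetoxy-5-hydroxy-7,3',4'-trimethoxyflavone · 16 target.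

## Analysis of the target

Compound 16 is a flavone: a benzo ring A fused to a γ-pyranone ring C, with an aryl ring B on C2. It has no stereocentre, so every problem is one of regiochemistry and chemoselectivity. Ring A carries a free hydroxyl at C5, hydrogen-bonded to the C4 carbonyl, and a methyl ether at C7. Ring B is oxygenated on four neighbouring carbons: free hydroxyls at C2' and C5' (a para-related hydroquinone pair) flank the methyl ethers at C3' and C4', and only C6' bears hydrogen. The hydroquinone is the sensitive part, since it is easily oxidised to the p-quinone, most readily as a phenoxide in air; ring C is also opened by hot hydroxide. The difficulty is to sort six oxygens into three phenols and three methyl ethers. In ring A this would normally mean telling apart the two meta-related oxygens of a phloroglucinol unit. The route rests on the fact that C5–H lies peri to the C4 carbonyl and is the only C–H bond that can form a five-membered metallacycle with it (metal, O, C4, C4a, C5). The C5 oxygen can therefore be introduced last, by carbonyl-directed C–H oxygenation of a 7-methoxyflavone whose ring A comes from the mono-phenol 7. The price is that ring B must pass through an acidic, oxidising step, which fixes its protecting groups at that stage as acetates.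

## Retrosynthetic reasoning

**16 ⇒ 15.** The two acyl C–O bonds on ring B are cut. The free hydroquinone is thereby exposed only in the last operation, and mild ester methanolysis leaves the methyl ethers and ring C alone.

**15 ⇒ 13 (through 14).** The C5–O bond is cut. This oxygen is the one that would turn ring A into a differentiated phloroglucinol. Without it, ring A carries a single methoxy group and no C5/C7 selectivity question remains. The forward reaction must oxygenate C5–H only and must not oxidise ring B. The C4 carbonyl fixes the site, and the acetates in 13 keep ring B electron-poor. The first-formed product is the trifluoroacetate 14, which is hydrolysed to 15 on work-up.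

**13 ⇒ 12 ⇒ 11.** The ring B protecting groups are exchanged. Acetates would not survive the basic and hot conditions under which the flavone is assembled, and benzyl ethers would not survive the strong acid and oxidant of the C–H oxygenation. Ring B is therefore built as the dibenzyl ether 11, freed to 12 and re-protected as 13.

**11 ⇒ 9 (through 10).** The O1–C2 bond is cut and C2–C3 is returned to the chalcone oxidation level. Compound 9 has only one hydroxyl ortho to the ketone, so the oxidative ring closure has no regiochemical choice. It passes through the flavanone 10.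

**9 ⇒ 6 + 7 (through 8).** The enone C=C bond (later C2–C3 of ring C) is cut. This is the most convergent division: 7 brings ring A with its acetyl group and 6 brings ring B with one carbon. Compound 6 cannot enolise, so the crossed aldol condensation via 8 can give only one product.

**6 ⇒ 4 (through 5).** The aryl–CHO bond is cut. Compound 4 is C2-symmetric, so its two free ring positions are equivalent, and each is activated by an ortho benzyloxy and a para methoxy group. Formylation through the iminium salt 5 can give only one isomer.

**4 ⇒ 3 ⇒ 2 ⇒ 1.** The benzyl ethers are removed, the hydroquinone 3 is traced to the quinone 2, and the quinone to the phenol 1. Compound 1 already has both methoxy groups and a free para position, so para-selective oxidation of the phenol places the fourth oxygen exactly where ring B needs it.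

## Alternatives that were turned down

**Alternative 1:** Ring A is folded from an open chain and not bought.
- Disconnection: the C4a–C8a bond of ring A, leading back to the cinnamoyl triketo ester A2 (methyl (E)-9-[2,5-bis(benzyloxy)-3,4-dimethoxyphenyl]-3,5,7-trioxonon-8-enoate).
- Forward key step: Mg(OMe)2 would chelate the poly-β-carbonyl chain, the C6 methylene would attack the C1 ester carbon in a Claisen condensation, and loss of methanol and enolisation would give the trihydroxychalcone A1.
- For: it follows the biosynthetic logic and makes all three ring A oxygens at once. The trihydroxyphenyl ketone of A1 is symmetrical, so later closure of ring C onto either ortho hydroxyl gives the same flavone. No oxidant meets ring B after assembly and no transition metal is needed. On these last two points it is stronger than the chosen route.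
- Against: A2 is a labile chain that needs several steps of dianion chemistry from 6. It can also cyclise in the aldol mode (C2 onto the C7 ketone) or lactonise to a pyrone. A1 then has three free phenols on ring A, and the 7-methyl ether must be placed selectively on the hydroxyl para to the ketone. That is the very differentiation the chosen route avoids, eased here only by hydrogen bonding of the two ortho hydroxyls. Oxidative cyclisation and debenzylation still follow.
- Comparison: the key step builds a ring that is commercially available as 7, and the sequence should be about two steps longer with more delicate intermediates. The chosen route offers stable, crystalline-type intermediates and defers the one demanding step to the end.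

**Alternative 2:** Ring C is assembled by aldehyde C–H functionalisation.
- Disconnection: the C3–C4 bond, giving 2,6-dihydroxy-4-methoxybenzaldehyde A4 and the aroyl sulfoxonium ylide A5.
- Forward key step: the cationic rhodium catalyst from [(C5Me5)RhCl2]2 and AgSbF6 would use a phenol of A4 to direct cleavage of the aldehyde C–H bond. The resulting acyl–rhodium species would take up the carbene from A5 with loss of dimethyl sulfoxide, and migratory insertion and protonation would give the 1,3-diketone A3. Acid then closes ring C.
- For: it is highly convergent. Because A4 is symmetrical the C5 hydroxyl is in place from the start. Ring B never meets an oxidant, and no benzyl-to-acetate exchange is needed. On convergence and on safety of ring B it is as strong as or stronger than the chosen route, and its step count is comparable or one lower.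
- Against: A4 is not a common stock phenol, and its preparation by formylation must choose between two kinds of activated ring position. A5 needs three further steps from 6 (oxidation to the acid, activation, ylide formation) and is a hindered, doubly ortho-substituted aroyl ylide. The second free phenol of A4 is a competing O–H insertion partner for the rhodium carbene. Rhodium and silver are spent at the fragment union, where the most material is processed.
- Comparison: the chosen route joins two cheap phenol-derived fragments by a metal-free aldol condensation. It keeps the single precious-metal step for the end, where the site is fixed by the geometry of the chelate and not by how a building block was made.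

**Alternative 3:** Ring B is built by ring expansion of a squarate.
- Disconnection: the C1'–C2' bond of ring B, leading back to the 4-alkenyl-4-hydroxycyclobutenone A7 and, further, to dimethyl squarate A8 plus a vinyl unit on the chromone.
- Forward key step: heating A7 would open the four-membered ring in a 4π process to a dienylketene. 6π closure between the ketene carbon and the terminal vinyl carbon, followed by enolisation, would give the hydroquinone ring B of the 5-O-benzyl ether A6.
- For: all four ring B oxygens come in defined positions from A8, two as methoxy groups and two from the carbonyl and carbinol carbons. Ring B needs no protecting groups and no quinone redox steps. On this point it is more economical than the chosen route.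
- Against: A7 requires a chromonyl-vinyl metal reagent to add to A8, yet the chromone is itself a ketone and a Michael acceptor, so it would have to be masked. Ring A must already carry a benzyloxy group at C5 and a methoxy group at C7, so the C5/C7 differentiation is kept in full and paid for in protecting-group steps. The free hydroquinone is liberated at high temperature, and a debenzylation still follows.
- Comparison: the key step is spent on ring B, which four simple steps from 1 provide, while the real difficulty in ring A is left untouched. The chosen route removes that difficulty and should be shorter.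

Key step: step 9

Remark on the chemistry: the target is achiral; the stereocentres of the in-flask intermediates 8 and 10 are racemic and are destroyed within the same step. Compounds 1 and 7 and all reagents are taken as commercial.

## Route

Step 1
Reactants: 1 2,3-dimethoxyphenol
Product: 2 2,3-dimethoxy-1,4-benzoquinone
Conditions: K2[ON(SO3)2] (Fremy's salt, 2.5 equiv), KH2PO4, H2O/acetone, 0 °C to rt
Reagents that add atoms: potassium nitrosodisulfonate (Fremy's salt), [K+].[K+].[O]N(S(=O)(=O)[O-])S(=O)(=O)[O-]
Why: Teuber oxidation: one equivalent of the nitroxide forms the phenoxyl radical, a second adds through oxygen at the free para position, and loss of imidodisulfonate gives the p-quinone. The para position of 1 is unsubstituted, so the p-quinone should form in preference to an o-quinone.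

Step 2
Reactants: 2 2,3-dimethoxy-1,4-benzoquinone
Product: 3 2,3-dimethoxybenzene-1,4-diol (2,3-dimethoxyhydroquinone)
Conditions: Na2S2O4, EtOAc/H2O, rt, under Ar
Reagents that add atoms: none
Why: Dithionite reduction of a quinone to its hydroquinone is fast and clean in a two-phase system. The air-sensitive product is carried on at once.

Step 3
Reactants: 3 2,3-dimethoxybenzene-1,4-diol
Product: 4 1,4-bis(benzyloxy)-2,3-dimethoxybenzene
Conditions: BnBr (2.4 equiv), K2CO3 (3 equiv), DMF, rt to 60 °C, Ar
Reagents that add atoms: benzyl bromide, BrCc1ccccc1
Why: Williamson ether synthesis on both phenols. Argon keeps the hydroquinone dianion from air oxidation, and the benzyl ethers will withstand the base of step 5 and the hot iodine/DMSO of step 6.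

Step 4
Reactants: 4 1,4-bis(benzyloxy)-2,3-dimethoxybenzene
Product: 6 2,5-bis(benzyloxy)-3,4-dimethoxybenzaldehyde, via aryl iminium dichlorophosphate 5 (not isolated)
Conditions: POCl3 (2 equiv), DMF, 0 °C then 70 °C; then ice/H2O
Reagents that add atoms: N,N-dimethylformamide, CN(C)C=O (formyl carbon); water, O (carbonyl oxygen)
Why: Vilsmeier–Haack formylation. Each free position of the tetra-alkoxybenzene is activated by an ortho and a para oxygen, and the C2 symmetry of 4 makes the two positions equivalent, so a single aldehyde should result after hydrolysis of iminium salt 5.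

Step 5
Reactants: 7 paeonol (1-(2-hydroxy-4-methoxyphenyl)ethan-1-one); 6 2,5-bis(benzyloxy)-3,4-dimethoxybenzaldehyde
Product: 9 (E)-3-[2,5-bis(benzyloxy)-3,4-dimethoxyphenyl]-1-(2-hydroxy-4-methoxyphenyl)prop-2-en-1-one, via racemic aldol adduct 8 (not isolated)
Conditions: KOH (50% aq.), EtOH, rt; then dil. HCl
Reagents that add atoms: none
Why: Claisen–Schmidt condensation. Only 7 can enolise and only 6 can act as the acceptor, and E1cB dehydration of aldol 8 should give the conjugated E-enone, the thermodynamically favoured geometry.

Step 6
Reactants: 9 (E)-3-[2,5-bis(benzyloxy)-3,4-dimethoxyphenyl]-1-(2-hydroxy-4-methoxyphenyl)prop-2-en-1-one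
Product: 11 2-[2,5-bis(benzyloxy)-3,4-dimethoxyphenyl]-7-methoxy-4H-chromen-4-one (2',5'-bis(benzyloxy)-7,3',4'-trimethoxyflavone), via racemic flavanone 10 (not isolated)
Conditions: I2 (10 mol%), DMSO, 130 °C; then aq. Na2S2O3
Reagents that add atoms: none
Why: Iodine-mediated oxidative cyclisation of a 2'-hydroxychalcone. Oxa-Michael closure gives flavanone 10, α-iodination and loss of HI give the flavone, and DMSO reoxidises HI to I2. The single ortho hydroxyl leaves one mode of closure.

Step 7
Reactants: 11 2-[2,5-bis(benzyloxy)-3,4-dimethoxyphenyl]-7-methoxy-4H-chromen-4-one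
Product: 12 2-(2,5-dihydroxy-3,4-dimethoxyphenyl)-7-methoxy-4H-chromen-4-one (2',5'-dihydroxy-7,3',4'-trimethoxyflavone)
Conditions: H2 (1 atm), 10% Pd/C, EtOAc/THF, rt; filtration under Ar
Reagents that add atoms: none
Why: Hydrogenolysis of aryl benzyl ethers. The cross-conjugated C2=C3 bond of ring C is normally untouched at atmospheric pressure if the reaction is stopped at full debenzylation, and the methyl ethers are inert.

Step 8
Reactants: 12 2-(2,5-dihydroxy-3,4-dimethoxyphenyl)-7-methoxy-4H-chromen-4-one
Product: 13 2-(2,5-diacetoxy-3,4-dimethoxyphenyl)-7-methoxy-4H-chromen-4-one (2',5'-diacetoxy-7,3',4'-trimethoxyflavone)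
Conditions: Ac2O, pyridine, DMAP (cat.), CH2Cl2, 0 °C to rt
Reagents that add atoms: acetic anhydride, CC(=O)OC(C)=O
Why: DMAP-catalysed acylation of both phenols. The acetates stop the hydroquinone from being oxidised and lower the electron density of ring B for the next step.

Step 9
Reactants: 13 2-(2,5-diacetoxy-3,4-dimethoxyphenyl)-7-methoxy-4H-chromen-4-one
Product: 15 2-(2,5-diacetoxy-3,4-dimethoxyphenyl)-5-hydroxy-7-methoxy-4H-chromen-4-one (2',5'-diacetoxy-5-hydroxy-7,3',4'-trimethoxyflavone), via C5 trifluoroacetate 14 (not isolated)
Conditions: [RuCl2(p-cymene)]2 (5 mol%), PhI(OCOCF3)2 (2 equiv), CF3CO2H/(CF3CO)2O, 80 °C; then H2O, aq. NaHCO3, rt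
Reagents that add atoms: [bis(trifluoroacetoxy)iodo]benzene, O=C(OI(OC(=O)C(F)(F)F)c1ccccc1)C(F)(F)F (its trifluoroacetate, which exchanges with the solvent acid OC(=O)C(F)(F)F, supplies the C5 oxygen)
Why: Chloride–trifluoroacetate exchange in the acid gives a cationic ruthenium trifluoroacetate that binds the C4 carbonyl oxygen of 13; carboxylate-assisted concerted metalation–deprotonation then cleaves the peri C5–H bond and gives a five-membered ruthenacycle (Ru, O, C4, C4a, C5). PhI(OCOCF3)2 oxidises this divalent ruthenium metallacycle to a tetravalent ruthenium trifluoroacetate, and C–O reductive elimination forms the C5–O bond as aryl trifluoroacetate 14 and returns divalent ruthenium. The aqueous work-up hydrolyses the very labile trifluoroacetate to the chelated phenol 15 while the two aryl acetates should stay. The closest known reaction type is the ruthenium-catalysed, ketone-directed ortho C–H hydroxylation of aryl ketones with hypervalent iodine oxidants in CF3CO2H/(CF3CO)2O, which has been shown at C5 of flavones and chromones. No ring is closed and no stereocentre is formed; one C–O bond is made. The step needs site selectivity for C5 over C3, C6, C8 and C6': only C5–H can reach a five-membered chelate with the carbonyl (C3–H would need a four-membered one and the ring B hydrogen is out of reach), so the substrate geometry fixes the site. It also needs C–H metalation to win over electron-transfer oxidation of ring B: the two acetates and the electron-poor chromone lower the electron density of the dimethoxyarene, and (CF3CO)2O keeps every phenol acylated, so neither ring B nor the new C5 oxygen meets the oxidant as a free phenol. Over-oxidation is excluded because ring A has only one peri hydrogen.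

Step 10
Reactants: 15 2-(2,5-diacetoxy-3,4-dimethoxyphenyl)-5-hydroxy-7-methoxy-4H-chromen-4-one
Product: 16 2-(2,5-dihydroxy-3,4-dimethoxyphenyl)-5-hydroxy-7-methoxy-4H-chromen-4-one (5,2',5'-trihydroxy-7,3',4'-trimethoxyflavone, the target)
Conditions: K2CO3 (3 equiv), degassed MeOH, Ar, 0 °C to rt; then 1 M HCl
Reagents that add atoms: none
Why: Base-mediated transesterification of aryl acetates with methanol is fast at or below room temperature and leaves methyl ethers and ring C intact. Exclusion of air and an acidic quench keep the hydroquinone phenoxide from oxidising to the quinone.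

## Compound list

1 | 2,3-dimethoxyphenol | COc1cccc(O)c1OC | starting material
2 | 2,3-dimethoxy-1,4-benzoquinone | COC1=C(OC)C(=O)C=CC1=O | intermediate
3 | 2,3-dimethoxybenzene-1,4-diol | COc1c(O)ccc(O)c1OC | intermediate
4 | 1,4-bis(benzyloxy)-2,3-dimethoxybenzene | COc1c(OCc2ccccc2)ccc(OCc2ccccc2)c1OC | intermediate
5 | N-{[2,5-bis(benzyloxy)-3,4-dimethoxyphenyl]methylidene}-N-methylmethanaminium dichlorophosphate | C[N+](C)=Cc1cc(OCc2ccccc2)c(OC)c(OC)c1OCc1ccccc1.[O-]P(=O)(Cl)Cl | intermediate (not isolated)
6 | 2,5-bis(benzyloxy)-3,4-dimethoxybenzaldehyde | O=Cc1cc(OCc2ccccc2)c(OC)c(OC)c1OCc1ccccc1 | intermediate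
7 | paeonol, 1-(2-hydroxy-4-methoxyphenyl)ethan-1-one | COc1ccc(C(C)=O)c(O)c1 | starting material
8 | racemic 3-[2,5-bis(benzyloxy)-3,4-dimethoxyphenyl]-3-hydroxy-1-(2-hydroxy-4-methoxyphenyl)propan-1-one | COc1ccc(C(=O)CC(O)c2cc(OCc3ccccc3)c(OC)c(OC)c2OCc2ccccc2)c(O)c1 | intermediate (not isolated)
9 | (E)-3-[2,5-bis(benzyloxy)-3,4-dimethoxyphenyl]-1-(2-hydroxy-4-methoxyphenyl)prop-2-en-1-one | COc1ccc(C(=O)/C=C/c2cc(OCc3ccccc3)c(OC)c(OC)c2OCc2ccccc2)c(O)c1 | intermediate
10 | racemic 2-[2,5-bis(benzyloxy)-3,4-dimethoxyphenyl]-7-methoxy-2,3-dihydro-4H-chromen-4-one | COc1ccc2c(c1)OC(c1cc(OCc3ccccc3)c(OC)c(OC)c1OCc1ccccc1)CC2=O | intermediate (not isolated)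
11 | 2-[2,5-bis(benzyloxy)-3,4-dimethoxyphenyl]-7-methoxy-4H-chromen-4-one | COc1ccc2c(=O)cc(-c3cc(OCc4ccccc4)c(OC)c(OC)c3OCc3ccccc3)oc2c1 | intermediate
12 | 2-(2,5-dihydroxy-3,4-dimethoxyphenyl)-7-methoxy-4H-chromen-4-one | COc1ccc2c(=O)cc(-c3cc(O)c(OC)c(OC)c3O)oc2c1 | intermediate
13 | 2-(2,5-diacetoxy-3,4-dimethoxyphenyl)-7-methoxy-4H-chromen-4-one | COc1ccc2c(=O)cc(-c3cc(OC(C)=O)c(OC)c(OC)c3OC(C)=O)oc2c1 | intermediate
14 | 2-(2,5-diacetoxy-3,4-dimethoxyphenyl)-7-methoxy-4-oxo-4H-chromen-5-yl trifluoroacetate | COc1cc(OC(=O)C(F)(F)F)c2c(=O)cc(-c3cc(OC(C)=O)c(OC)c(OC)c3OC(C)=O)oc2c1 | intermediate (not isolated)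
15 | 2-(2,5-diacetoxy-3,4-dimethoxyphenyl)-5-hydroxy-7-methoxy-4H-chromen-4-one | COc1cc(O)c2c(=O)cc(-c3cc(OC(C)=O)c(OC)c(OC)c3OC(C)=O)oc2c1 | intermediate
16 | 2-(2,5-dihydroxy-3,4-dimethoxyphenyl)-5-hydroxy-7-methoxy-4H-chromen-4-one | COc1cc(O)c2c(=O)cc(-c3cc(O)c(OC)c(OC)c3O)oc2c1 | target

## Step count and risk

Total: 10 steps. Longest linear sequence: 10 steps (1 to 16); paeonol 7 enters at step 5.

**Step 9 (key step).**
- What may go wrong: electron transfer from the dimethoxyarene of ring B to the hypervalent iodine oxidant, leading to decomposition. The chromone carbonyl is a weak donor in strong acid, so metalation may be slow and conversion incomplete. The acetate on C5' could direct a competing oxygenation at C6'. Acyl exchange of the acetates in the hot acid anhydride would give mixed esters; this is harmless, since the crude mixture can be taken straight through step 10.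
- Fallback: the late C–H oxidation is given up and the C5 oxygen is brought in with ring A. Setting out from 6, Claisen–Schmidt condensation (KOH, EtOH) with commercial 1-(2,6-dihydroxy-4-methoxyphenyl)ethan-1-one F1 passes through the racemic aldol adduct F2 and gives the 2',6'-dihydroxychalcone F3. I2 in DMSO at 130 °C closes this through the racemic 5-hydroxyflavanone F4 to 2',5'-bis(benzyloxy)-5-hydroxy-7,3',4'-trimethoxyflavone F5; the two ortho hydroxyls are equivalent, so the closure has no regiochemical choice. Hydrogenolysis (H2, Pd/C) then returns to the route at 16.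

**Step 4.**
- What may go wrong: slow electrophilic substitution at a position next to a bulky benzyloxy group, and partial loss of a benzyl ether under the hot acidic chlorophosphate conditions.
- Fallback: setting out from 4, NBS in MeCN at 0 °C gives 1,4-bis(benzyloxy)-5-bromo-2,3-dimethoxybenzene F6. Bromine–lithium exchange with n-BuLi in THF at −78 °C, which is faster than benzylic deprotonation, gives [2,5-bis(benzyloxy)-3,4-dimethoxyphenyl]lithium F7. Addition to DMF gives the lithium hemiaminal alkoxide F8, and aqueous work-up returns to the route at 6.

**Step 6.**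
- What may go wrong: cleavage of a benzyl ether by the HI formed in the iodine cycle at 130 °C, or stalling at the flavanone stage.
- Fallback: setting out from 9, NaOAc in refluxing EtOH closes the ring to the flavanone 10, which is isolated this time. DDQ in refluxing dioxane then dehydrogenates it by hydride abstraction, returning to the route at 11. No new compound is needed (entry F0 below).

**Step 7.**
- What may go wrong: over-reduction of the C2=C3 bond of ring C on prolonged hydrogenation, and air oxidation of the electron-rich hydroquinone during filtration and concentration.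
- Fallback: the air-sensitive phenol is not isolated. Setting out from 11, oxidative debenzylation with (NH4)2Ce(NO3)6 in MeCN/H2O at 0 °C gives the air-stable 2-(7-methoxy-4-oxo-4H-chromen-2-yl)-5,6-dimethoxy-1,4-benzoquinone F9. Reductive acetylation (Zn dust, Ac2O, NaOAc) reduces this to 12 in the flask and acetylates it at once, returning to the route at 13.

## Further compounds

F1 | step 9 | 1-(2,6-dihydroxy-4-methoxyphenyl)ethan-1-one | COc1cc(O)c(C(C)=O)c(O)c1
F2 | step 9 | racemic 3-[2,5-bis(benzyloxy)-3,4-dimethoxyphenyl]-1-(2,6-dihydroxy-4-methoxyphenyl)-3-hydroxypropan-1-one | COc1cc(O)c(C(=O)CC(O)c2cc(OCc3ccccc3)c(OC)c(OC)c2OCc2ccccc2)c(O)c1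
F3 | step 9 | (E)-3-[2,5-bis(benzyloxy)-3,4-dimethoxyphenyl]-1-(2,6-dihydroxy-4-methoxyphenyl)prop-2-en-1-one | COc1cc(O)c(C(=O)/C=C/c2cc(OCc3ccccc3)c(OC)c(OC)c2OCc2ccccc2)c(O)c1
F4 | step 9 | racemic 2-[2,5-bis(benzyloxy)-3,4-dimethoxyphenyl]-5-hydroxy-7-methoxy-2,3-dihydro-4H-chromen-4-one | COc1cc(O)c2c(c1)OC(c1cc(OCc3ccccc3)c(OC)c(OC)c1OCc1ccccc1)CC2=O
F5 | step 9 | 2-[2,5-bis(benzyloxy)-3,4-dimethoxyphenyl]-5-hydroxy-7-methoxy-4H-chromen-4-one | COc1cc(O)c2c(=O)cc(-c3cc(OCc4ccccc4)c(OC)c(OC)c3OCc3ccccc3)oc2c1
F6 | step 4 | 1,4-bis(benzyloxy)-5-bromo-2,3-dimethoxybenzene | COc1c(OCc2ccccc2)cc(Br)c(OCc2ccccc2)c1OC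
F7 | step 4 | [2,5-bis(benzyloxy)-3,4-dimethoxyphenyl]lithium | [Li]c1cc(OCc2ccccc2)c(OC)c(OC)c1OCc1ccccc1
F8 | step 4 | racemic lithium [2,5-bis(benzyloxy)-3,4-dimethoxyphenyl](dimethylamino)methanolate | [Li+].CN(C)C([O-])c1cc(OCc2ccccc2)c(OC)c(OC)c1OCc1ccccc1
F0 | step 6 | none | none
F9 | step 7 | 2-(7-methoxy-4-oxo-4H-chromen-2-yl)-5,6-dimethoxy-1,4-benzoquinone | COc1ccc2c(=O)cc(C3=CC(=O)C(OC)=C(OC)C3=O)oc2c1
A1 | alternative 1 | (E)-2',4',6'-trihydroxy-2,5-bis(benzyloxy)-3,4-dimethoxychalcone | O=C(/C=C/c1cc(OCc2ccccc2)c(OC)c(OC)c1OCc1ccccc1)c1c(O)cc(O)cc1O
A2 | alternative 1 | methyl (E)-9-[2,5-bis(benzyloxy)-3,4-dimethoxyphenyl]-3,5,7-trioxonon-8-enoate | COC(=O)CC(=O)CC(=O)CC(=O)/C=C/c1cc(OCc2ccccc2)c(OC)c(OC)c1OCc1ccccc1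
A3 | alternative 2 | 1-(2,6-dihydroxy-4-methoxyphenyl)-3-[2,5-bis(benzyloxy)-3,4-dimethoxyphenyl]propane-1,3-dione | O=C(CC(=O)c1cc(OCc2ccccc2)c(OC)c(OC)c1OCc1ccccc1)c1c(O)cc(OC)cc1O
A4 | alternative 2 | 2,6-dihydroxy-4-methoxybenzaldehyde | COc1cc(O)c(C=O)c(O)c1
A5 | alternative 2 | 1-[2,5-bis(benzyloxy)-3,4-dimethoxyphenyl]-2-[dimethyl(oxo)-λ6-sulfanylidene]ethan-1-one | CS(C)(=O)=CC(=O)c1cc(OCc2ccccc2)c(OC)c(OC)c1OCc1ccccc1
A6 | alternative 3 | 5-(benzyloxy)-2-(2,5-dihydroxy-3,4-dimethoxyphenyl)-7-methoxy-4H-chromen-4-one | COc1cc(OCc2ccccc2)c2c(=O)cc(-c3cc(O)c(OC)c(OC)c3O)oc2c1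
A7 | alternative 3 | racemic 4-{(E)-2-[5-(benzyloxy)-7-methoxy-4-oxo-4H-chromen-2-yl]ethenyl}-4-hydroxy-2,3-dimethoxycyclobut-2-en-1-one | COC1=C(OC)C(O)(/C=C/c2cc(=O)c3c(OCc4ccccc4)cc(OC)cc3o2)C1=O
A8 | alternative 3 | dimethyl squarate, 3,4-dimethoxycyclobut-3-ene-1,2-dione | COC1=C(OC)C(=O)C1=O
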